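**Assumptions (one line each)**
- The target has no stereocenters: C(CH3)2OH and the chromene C(CH3)2 each carry two identical methyls. No enantiocontrol is needed, and every intermediate is achiral except the racemic alcohol **5**, whose stereocenter is destroyed in Step 5.
- I read the SMILES literally. The A-ring is 5,8-dihydroxy with the 3-hydroxy-3-methylbutyl group at C6 and H at C7. The B-ring is 2'-OH with a 2,2-dimethylchromene fused at C4'/C5'.

## Retrosynthesis (rings in order of formation)
1. The target comes from removal of three MOM groups from a pyranoisoflavone.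
2. The 2,2-dimethylchromene ring is formed last, from the 4'-OH and prenal (oxa-6π annulation). A 2'-OMOM group blocks angular closure.
3. The isoflavone (C3–C1' bond and pyranone ring) is made in one bold step by hypervalent-iodine 1,2-aryl migration of a 2'-hydroxychalcone, not by cross-coupling.
4. The chalcone comes from Claisen–Schmidt condensation of acetophenone **10** with aldehyde **12**.
5. **10** is built from hydroquinone by directed ortho-metalation/hydroxylation, ortho-formylation, conversion to the methyl ketone, and iodination/Sonogashira/hydrogenation to install the chain.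

## Route

**Step 1**
Reactants: **1** hydroquinone
Product: **2** 1,4-bis(methoxymethoxy)benzene
Conditions: MOMCl, iPr2NEt, CH2Cl2, 0 °C → rt
Reagents that add atoms: MOMCl, ClCOC
Why: Williamson-type bis-MOM protection gives a strong directed-metalation group and an acid-labile phenol protecting group.

**Step 2**
Reactants: **2**
Product: **3** 2,5-bis(methoxymethoxy)phenol
Conditions: s-BuLi, TMEDA, THF, −78 °C; then B(OMe)3; then 30% H2O2, 2 M NaOH, 0 °C
Reagents that add atoms: H2O2, OO (supplies the phenolic O). B(OMe)3 is only a transient trap and nothing from it is retained.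
Why: Directed ortho-metalation (MOM as DMG) followed by borylation and boronate oxidation installs the ring-forming oxygen with exact regiocontrol.

**Step 3**
Reactants: **3**
Product: **4** 2-hydroxy-3,6-bis(methoxymethoxy)benzaldehyde
Conditions: MgCl2, Et3N, (CH2O)n, THF, 70 °C
Reagents that add atoms: paraformaldehyde, C=O
Why: Casnati–Skattebøl ortho-formylation. The only free position ortho to the OH (C6) is flanked by OMOM, so the product is unambiguous.

**Step 4**
Reactants: **4**
Product: **5** rac-1-[2-hydroxy-3,6-bis(methoxymethoxy)phenyl]ethan-1-ol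
Conditions: MeMgBr (3 equiv), THF, 0 °C
Reagents that add atoms: MeMgBr, C[Mg]Br
Why: Grignard addition to the aldehyde (one equivalent is consumed by the phenol).

**Step 5**
Reactants: **5**
Product: **6** 1-[2-hydroxy-3,6-bis(methoxymethoxy)phenyl]ethan-1-one
Conditions: MnO2 (10 equiv), CH2Cl2, rt
Reagents that add atoms: none
Why: MnO2 oxidation of a benzylic alcohol removes the stereocenter and gives the o-hydroxyacetophenone.

**Step 6**
Reactants: **6**
Product: **7** 1-[2-hydroxy-5-iodo-3,6-bis(methoxymethoxy)phenyl]ethan-1-one
Conditions: NIS (1.05 equiv), MeCN, 0 °C → rt, dark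
Reagents that add atoms: NIS, O=C1CCC(=O)N1I
Why: Electrophilic iodination goes to C5, which is para to the free OH, ortho to OMOM and meta to the acyl group. This is the carbon that becomes C6 of the chromone.

**Step 7**
Reactants: **7**; **8** 2-methylbut-3-yn-2-ol
Product: **9** 1-[2-hydroxy-5-(3-hydroxy-3-methylbut-1-yn-1-yl)-3,6-bis(methoxymethoxy)phenyl]ethan-1-one
Conditions: PdCl2(PPh3)2 (5 mol%), CuI (10 mol%), Et3N, DMF, 60 °C
Reagents that add atoms: none beyond reactant 8
Why: Sonogashira coupling tolerates the free phenol and the tertiary propargylic alcohol.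

**Step 8**
Reactants: **9**
Product: **10** 1-[2-hydroxy-5-(3-hydroxy-3-methylbutyl)-3,6-bis(methoxymethoxy)phenyl]ethan-1-one
Conditions: H2 (1 atm), 10% Pd/C, EtOAc, rt
Reagents that add atoms: none (only H added)
Why: Alkyne hydrogenation gives the saturated tertiary-alcohol side chain. The aryl ketone and MOM ethers are untouched.

**Step 9**
Reactants: **11** 4-(benzyloxy)-2-hydroxybenzaldehyde
Product: **12** 4-(benzyloxy)-2-(methoxymethoxy)benzaldehyde
Conditions: MOMCl, iPr2NEt, CH2Cl2, 0 °C → rt
Reagents that add atoms: MOMCl, ClCOC
Why: MOM protection gives orthogonal 2'-OMOM/4'-OBn protection. The OMOM later blocks the 2'-OH and hinders the angular chromene closure.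

**Step 10**
Reactants: **10**; **12**
Product: **13** (E)-2'-hydroxychalcone, 1-[2-hydroxy-5-(3-hydroxy-3-methylbutyl)-3,6-bis(MOMO)phenyl]-3-[4-(benzyloxy)-2-(MOMO)phenyl]prop-2-en-1-one
Conditions: KOH (50% aq., 8 equiv), EtOH, 25 °C, 3 d
Reagents that add atoms: none beyond the reactants
Why: Claisen–Schmidt aldol condensation with base-stable MOM/Bn groups; the E-enone forms under thermodynamic control.

**Step 11 (key step)**
Reactants: **13**
Product: **14** 5,8-bis(MOMO)-6-(3-hydroxy-3-methylbutyl)-3-[4-(benzyloxy)-2-(MOMO)phenyl]chromen-4-one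
Conditions: PhI(OH)OTs (HTIB, 1.5 equiv), HC(OMe)3/MeOH (5:1), 25 °C; then PPTS (0.3 equiv), 40 °C
Reagents that add atoms: none; the OMe groups of the intermediate acetal are lost as MeOH on cyclodehydration
Why: Oxidative 1,2-aryl migration of a 2'-hydroxychalcone (Tl(III)/I(III) type). The iodonium-activated enone is captured by MeOH, the electron-rich 2,4-dioxyaryl group migrates through a phenonium ion to give ArCO-CH(Ar')-CH(OMe)2, and the 2'-OH cyclizes and eliminates MeOH to give the isoflavone. This forms the C3–aryl bond and the pyranone in one step without a cross-coupling, and no stereocenter is involved.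

**Step 12**
Reactants: **14**
Product: **15** 4'-hydroxy-isoflavone (tris-MOM)
Conditions: H2 (1 atm), 10% Pd/C, EtOAc, 25 °C, 1 h
Reagents that add atoms: none (benzyl is removed)
Why: Hydrogenolysis of the aryl benzyl ether is fast and selective. The MOM ethers and tertiary alcohol are stable, and the chromone C2=C3 is not reduced in this short time. The chromene is not yet present.

**Step 13**
Reactants: **15**; **16** 3-methylbut-2-enal (prenal)
Product: **17** pyranoisoflavone, tris-MOM
Conditions: prenal (3 equiv), pyridine, 125 °C, sealed tube, 16 h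
Reagents that add atoms: none beyond reactant 16
Why: Phenol–enal condensation (Knoevenagel-type) gives an o-quinone methide that undergoes oxa-6π electrocyclization to the 2,2-dimethyl-2H-chromene. Closure occurs at C5' (ortho to 4'-OH, para to 2'-OMOM), because C3' is hindered by the 2'-OMOM and the A-ring phenols are masked.

**Step 14**
Reactants: **17**
Product: **18** target
Conditions: ZnBr2 (6 equiv), n-PrSH (12 equiv), CH2Cl2, 0 °C → rt, Ar
Reagents that add atoms: none
Why: Lewis-acid/thiol cleavage of the MOM ethers is mild enough for the tertiary alcohol and chromene, and the thiol helps keep the 5,8-hydroquinone reduced. Work up and store under argon.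

## Compound list
1 | hydroquinone | Oc1ccc(O)cc1 | starting material
2 | 1,4-bis(methoxymethoxy)benzene | COCOc1ccc(OCOC)cc1 | intermediate
3 | 2,5-bis(methoxymethoxy)phenol | COCOc1ccc(OCOC)c(O)c1 | intermediate
4 | 2-hydroxy-3,6-bis(methoxymethoxy)benzaldehyde | O=Cc1c(OCOC)ccc(OCOC)c1O | intermediate
5 | rac-1-[2-hydroxy-3,6-bis(MOMO)phenyl]ethanol | CC(O)c1c(OCOC)ccc(OCOC)c1O | intermediate
6 | 1-[2-hydroxy-3,6-bis(MOMO)phenyl]ethanone | CC(=O)c1c(OCOC)ccc(OCOC)c1O | intermediate
7 | 5-iodo ketone | CC(=O)c1c(OCOC)c(I)cc(OCOC)c1O | intermediate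
8 | 2-methylbut-3-yn-2-ol | C#CC(C)(C)O | starting material
9 | alkynyl ketone | CC(=O)c1c(OCOC)c(C#CC(C)(C)O)cc(OCOC)c1O | intermediate
10 | 5-(3-hydroxy-3-methylbutyl) ketone | CC(=O)c1c(OCOC)c(CCC(C)(C)O)cc(OCOC)c1O | intermediate
11 | 4-(benzyloxy)-2-hydroxybenzaldehyde | O=Cc1ccc(OCc2ccccc2)cc1O | starting material
12 | 4-(benzyloxy)-2-(MOMO)benzaldehyde | O=Cc1ccc(OCc2ccccc2)cc1OCOC | intermediate
13 | 2'-hydroxychalcone | O=C(/C=C/c1ccc(OCc2ccccc2)cc1OCOC)c1c(OCOC)c(CCC(C)(C)O)cc(OCOC)c1O | intermediate
14 | 4'-OBn isoflavone, tris-MOM | CC(C)(O)CCc1cc(OCOC)c2occ(-c3ccc(OCc4ccccc4)cc3OCOC)c(=O)c2c1OCOC | intermediate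
15 | 4'-OH isoflavone, tris-MOM | CC(C)(O)CCc1cc(OCOC)c2occ(-c3ccc(O)cc3OCOC)c(=O)c2c1OCOC | intermediate
16 | 3-methylbut-2-enal | CC(C)=CC=O | starting material
17 | pyranoisoflavone, tris-MOM | CC(C)(O)CCc1cc(OCOC)c2occ(-c3cc4c(cc3OCOC)OC(C)(C)C=C4)c(=O)c2c1OCOC | intermediate
18 | target | CC(C)(O)CCc1cc(O)c2occ(-c3cc4c(cc3O)OC(C)(C)C=C4)c(=O)c2c1O | target

## Totals
Total steps: 14. Longest linear sequence: 13 steps (hydroquinone → 18, through Steps 1–8 and 10–14).

## Three steps most likely to fail
1. **Step 11 (oxidative aryl migration).** The I(III) reagent may oxidize the electron-rich bis-MOM hydroquinone ring to a quinone, or the TsOH/PPTS may strip MOM groups.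
   Fallback: abandon the rearrangement and use Suzuki–Miyaura coupling. Convert ketone **10** to the 3-iodochromone (DMF-DMA, then cyclization, then I2) and couple it with a pre-built 2-OMOM-7-hydroxychromene-6-boronate.
2. **Step 13 (chromene annulation).** Linear/angular selectivity and yield are uncertain, and the 4'-OH may undergo side reactions with prenal at 125 °C.
   Fallback: a propargyl-ether Claisen route. Alkylate the 4'-OH of **15** with 3-chloro-3-methylbut-1-yne (CuCl, DBU), then thermally cyclize the aryl propargyl ether (PhNEt2, reflux). The alkyne-to-chromene closure goes through a different mechanism.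
3. **Step 2 (DoM/boronate oxidation on the electron-rich bis-MOM arene).** Over-oxidation to the quinone, or double lithiation, would give low yields.
   Fallback: start from commercial 2,5-dihydroxybenzaldehyde. Bis-MOM protect it, then do a Baeyer–Villiger/Dakin-type oxidation (mCPBA, then methanolysis of the formate) to reach **3**.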